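Numbering used throughout: the furo[3,2-c]pyran-4-one core is O1, C2, C3, C3a, C4 (lactone C=O), O5, C6, C7, C7a. Ring A is the fused 2-pyranone, ring B the dihydrofuran, ring C the 4-hydroxy-2-pyranone on C3 (atoms O1′ to C6′). Compound numbers are those of the steps.

## The problem

Compound 18 is a 2,3-dihydro-4H-furo[3,2-c]pyran-4-one in which a 2-pyranone (ring A) shares its C3a–C7a bond with a dihydrofuran (ring B); C2 carries a 3,4-dihydroxyphenyl group, C3 a 4-hydroxy-2-pyranone (ring C) bound through C6′, and C6 an (E)-4-hydroxystyryl group. The only stereocentres are the adjacent C2 and C3, trans and (2S,3S). Trans is the more stable arrangement, so one secure centre can correct the other by equilibration, but the absolute configuration must be introduced deliberately at one of them and is lost whenever both become labile together, as in any opening of ring B to an alkene. Three features forbid rough treatment. C3–H is flanked by two pyranones and lies beta to O1, whose departure as a 4-oxidopyranone opens ring B under base. The C2–O1 bond is a para-oxygenated benzylic ether of a vinylogous acid and ionises under strong acid, or through a quinone methide once the para hydroxyl is free and deprotonated. The styryl double bond rules out hydrogenolysis and strong electrophiles, so the phenols must stay masked to the last step, and ring C, which is nucleophilic at C3′ towards aldehydes, should appear late. The feature that opens the synthesis is that ring B with a carboxyl-level carbon on C3 is the ring-contracted isomer of a 2-aryl-2,3-dihydropyrano[4,3-b]pyran-4,5-dione: moving the ring-fusion carbon from the ketone carbon to the neighbouring CH2 creates C3–C3a and ring B and turns the ketone carbon into an ester from which ring C can be grown, and that precursor has a single stereocentre, C2, from which the shift then sets C3.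

## Retrosynthesis

**18 from 17.** The three phenolic O–benzyl bonds are cut last. Benzyl ethers survive the acid of the key step, methoxide, an enolate and heat, and they can be removed by a boron Lewis acid without reduction, which the styryl group demands. The ring C hydroxyl needs no protection because ring C is made in the preceding step. The forward reaction must be non-basic, since 18 has a free hydroxyl para to C2.

**17 from 15, and 15 from 11 and 12.** Ring C is cut at the lactone bond O1′–C2′ and at C5′–C6′. This traces it to acylketene 16, released thermally from dioxinone 15, and 15 to the acyl carbon of acid 11 and the methyl carbon of dioxinone 12. The closure is neutral, which suits the base-labile C3–H. Building ring C before the styryl group was rejected, because a free 4-hydroxy-2-pyranone would itself condense with aldehyde 10 at C3′. The forward acylation must be done cold and quenched before C3 suffers.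

**11 from 9 and 10.** The styryl C=C bond is cut to the ring A methyl group of acid 9 and aldehyde 10. Placing this vinylogous aldol condensation at the carboxylic acid stage is deliberate: as the carboxylate, C3–H cannot be removed by methoxide, so neither epimerisation nor beta-elimination of O1 is possible. The ring A methyl remains the only acidic position that can dehydrate irreversibly.

**9 from 8.** Only the ester O–methyl group is removed. The forward cleavage must spare the ring A lactone and C3–H, which points to a neutral tin hydroxide, not aqueous alkali.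

**8 from 5 (key disconnection).** The C3–C3a bond is cut and C3a is reattached to the ester carbon, which expands ring B to the six-membered ketone 5. This removes one stereocentre and the ester, and reaches a flavanone analogue with only C2. The forward step is an oxidative 1,2-shift through enol ether 6 and iodanyl ketal 7. It must move the ring bond rather than the C2 aryl group, and must be faster than acid ionisation at C2.

**5 from 3 and 4.** The C2–aryl bond is cut to the flat, achiral pyranone-fused 4-pyranone 3 and boronic acid 4. Closing O1–C2 by oxa-Michael addition was the neighbouring option. It was set aside because it forms the stereocentre in a reversible step whose reverse is the racemisation path, and because it has no asymmetric precedent on so acidic a hydroxypyranone. Catalytic asymmetric conjugate arylation makes C2 in an irreversible C–C bond formation under base-free conditions and has close precedent on chromones.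

**3 from 1.** O1–C2 and C2–C3 are cut, with C2 coming from a formamide acetal by way of enaminone 2. This leads to dehydroacetic acid 1, which already holds ring A, its methyl group and the acetyl carbons C3 and C4.

## Roads not taken

**Alternative 1:** Ring B is cut at O1–C2 and C2–C3. In the forward sense a chiral benzylic sulfonium ylide A3 (the enantiomer required for A1) adds through its carbon to the exocyclic carbon of the alkylidene pyrandione A2, and the ring A enolate oxygen then displaces the sulfide to give the tetrabenzyl ether A1.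
- Merits: it is convergent, ring C and the styryl group are already in place, both stereocentres arise in one step, and one deprotection finishes the synthesis.
- Weak points: A2 is a cross-conjugated, doubly activated acceptor that must be made in situ and readily takes up a second hydroxypyranone. The C3–H of the betaine lies between two pyranones and can epimerise before closure. Enantiocontrol rests on a reversible addition of a semi-stabilised ylide. Closure through carbon to a cyclopropane competes with closure through oxygen.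
- Comparison: this road is shorter and more convergent than the chosen plan. Against that, the chosen plan sets a single stereocentre by a catalytic C–C bond formation with close precedent, passes only through stable, isolable intermediates, and relays the configuration by a stereospecific shift.

**Alternative 2:** The cuts are C4–O5 and O1–C7a. On heating with a sulfonic acid, the enol oxygen of the diketone side chain of acyl lactone A5 attacks the lactone carbonyl to form ring A, and the released C2 hydroxyl condenses with the C7a carbonyl to form ring B, giving silyl ether A4.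
- Merits: both stereocentres are fixed on a simple trans butyrolactone by established methods before any pyranone exists. The styryl group arrives with the side chain, two rings form in one operation, and no oxidant is needed.
- Weak points: C3 of A4 carries a CH2O–silyl group two oxidation levels below the carbon needed for ring C, so desilylation and two oxidations precede the same ring C construction. The hot acid can ionise the electron-rich benzylic C2–O bond, add the diketone enol to the styryl enone, or remove the silyl group.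
- Comparison: stereochemical security at the outset is better here than in the chosen plan. The chosen plan answers with a C3 carbon born at the carboxyl level and a sequence several steps shorter.

**Alternative 3:** Only O1–C2 is cut. Anodic oxidation of the free phenol of A7 gives a para-quinone methide, and the ring A hydroxyl adds to its exocyclic carbon to give A6.
- Merits: it is biomimetic and late-stage, only C3 must be set beforehand with C2 following by trans closure, and A6 already has one phenol free.
- Weak points: A7 holds other electron-rich π systems (the alkoxystyryl pyranone and the enolic pyranone) that oxidise at similar potentials. The quinone methide can tautomerise through the acidic C3–H to a stilbene, which erases C3. No reliable asymmetric entry to the C3 centre of A7, flanked by two pyranones, is evident.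
- Comparison: the endgame is the shortest of all. The chosen plan sets against it a defined catalytic source of absolute configuration and a key step in which C3 is formed and fixed in the same event.

Key step: step 3

Assumption: the (R)-configured pyridine–oxazoline ligand is taken to give (2S)-5, by transfer of the facial preference this catalyst shows with cyclic enones and chromones; the sense is to be confirmed on 5 and the ligand antipode used if it is reversed.

## Route

Step 1
Reactants: 1 dehydroacetic acid (3-acetyl-4-hydroxy-6-methyl-2H-pyran-2-one)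
Product: 3 7-methyl-4H,5H-pyrano[4,3-b]pyran-4,5-dione, via enaminone 2 (not isolated)
Conditions: Me2NCH(OMe)2, PhMe, 110 °C; then conc. HCl, CH2Cl2, 40 °C
Reagents that add atoms: N,N-dimethylformamide dimethyl acetal, COC(OC)N(C)C
Why: Condensation of the activated acetyl group with the formamide acetal gives enaminone 2; acid then drives addition of the 4-hydroxyl to the enaminone beta carbon and loss of dimethylamine, the standard enaminone route to chromones applied to the pyranone analogue.

Step 2
Reactants: 3 7-methyl-4H,5H-pyrano[4,3-b]pyran-4,5-dione; 4 [3,4-bis(benzyloxy)phenyl]boronic acid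
Product: 5 (2S)-2-[3,4-bis(benzyloxy)phenyl]-7-methyl-2,3-dihydro-4H,5H-pyrano[4,3-b]pyran-4,5-dione
Conditions: Pd(OCOCF3)2 (5 mol %), (R)-t-BuPyOx [(R)-4-tert-butyl-2-(pyridin-2-yl)-4,5-dihydrooxazole] (6 mol %), NH4PF6, H2O, ClCH2CH2Cl, 40 °C
Reagents that add atoms: none
Why: Palladium-catalysed asymmetric conjugate addition of an arylboronic acid to a chromone-type 4-pyranone; the aryl group is delivered to C2 on the face selected by the chiral ligand in an irreversible C–C bond formation, and the base-free, slightly acidic medium should spare the product from retro-oxa-Michael opening; the trisubstituted, oxygen-bearing C7 of the 2-pyranone is a much poorer acceptor than C2.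

Step 3
Reactants: 5 (2S)-2-[3,4-bis(benzyloxy)phenyl]-7-methyl-2,3-dihydro-4H,5H-pyrano[4,3-b]pyran-4,5-dione
Product: 8 methyl (2S,3S)-2-[3,4-bis(benzyloxy)phenyl]-6-methyl-4-oxo-2,3-dihydro-4H-furo[3,2-c]pyran-3-carboxylate, via enol ether 6 (not isolated), via iodanyl ketal 7 (not isolated)
Conditions: PhI(OAc)2 (1.2 equiv), HC(OMe)3, H2SO4 (cat.), 0 °C to rt
Reagents that add atoms: trimethyl orthoformate, COC(OC)OC
Why: Proposed new method: the closest known reaction is the oxidative ring contraction of flavanones and chroman-4-ones by PhI(OAc)2 or Tl(NO3)3 in trimethyl orthoformate to trans-2-aryl-2,3-dihydrobenzofuran-3-carboxylates, which has not been run where the migrating carbon is the ring-fusion carbon of a 2-pyranone. Acid and orthoformate turn the C4 ketone of 5 into enol ether 6, the iodane attacks C3 and methanol adds to give ketal 7, with the bulky iodanyl group equatorial and trans to the C2 aryl group. The C4–C4a ring bond, antiperiplanar to C3–I, then shifts to C3 as iodobenzene leaves, and the dimethoxycarbenium ion left at the old C4 is demethylated by acetate to the methyl ester. Ring B thus closes by a suprafacial 1,2-shift of an alkenyl carbon (contraction from six to five members), not by a cyclisation. The new stereocentre C3 is set by inversion at the iodine-bearing carbon, which places the ester trans to the aryl group; C2 is not touched, so (2S)-5 should give (2S,3S)-8, which is also the thermodynamic isomer. The step needs the ring bond to migrate in preference to the C2 aryl group: the axial methoxy group of ketal 7 disfavours the diaxial conformer an aryl shift requires, and O1, a vinylogous ester oxygen, stabilises a C2 cation poorly. The migrating carbon is the nucleophilic beta carbon of the pyranone enol ether and can bridge as an alkoxyaryl carbon does.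

Step 4
Reactants: 8 methyl (2S,3S)-2-[3,4-bis(benzyloxy)phenyl]-6-methyl-4-oxo-2,3-dihydro-4H-furo[3,2-c]pyran-3-carboxylate
Product: 9 (2S,3S)-2-[3,4-bis(benzyloxy)phenyl]-6-methyl-4-oxo-2,3-dihydro-4H-furo[3,2-c]pyran-3-carboxylic acid
Conditions: Me3SnOH, ClCH2CH2Cl, 80 °C; then aq. HCl
Reagents that add atoms: trimethyltin hydroxide, C[Sn](C)(C)O
Why: Trimethyltin hydroxide cleaves methyl esters under essentially neutral conditions, so the ring A lactone and the base-labile C3–H should be spared; any epimerisation at C3 would return to trans because C2 is fixed.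

Step 5
Reactants: 9 (2S,3S)-2-[3,4-bis(benzyloxy)phenyl]-6-methyl-4-oxo-2,3-dihydro-4H-furo[3,2-c]pyran-3-carboxylic acid; 10 4-(benzyloxy)benzaldehyde
Product: 11 (2S,3S)-2-[3,4-bis(benzyloxy)phenyl]-6-[(E)-2-[4-(benzyloxy)phenyl]ethenyl]-4-oxo-2,3-dihydro-4H-furo[3,2-c]pyran-3-carboxylic acid
Conditions: Mg(OMe)2 (4 equiv), MeOH, 65 °C; then cold aq. HCl
Reagents that add atoms: none
Why: Vinylogous aldol condensation of a 4-alkoxy-6-methyl-2-pyranone with an aromatic aldehyde under Mg(OMe)2, the standard route to 6-styryl-2-pyranones; dehydration gives the conjugated (E)-alkene, and the magnesium carboxylate makes C3–H non-acidic, so ring B cannot open by beta-elimination or retro-aldol cleavage.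

Step 6
Reactants: 11 (2S,3S)-2-[3,4-bis(benzyloxy)phenyl]-6-[(E)-2-[4-(benzyloxy)phenyl]ethenyl]-4-oxo-2,3-dihydro-4H-furo[3,2-c]pyran-3-carboxylic acid; 12 2,2,6-trimethyl-4H-1,3-dioxin-4-one
Product: 15 6-{2-[(2S,3S)-2-[3,4-bis(benzyloxy)phenyl]-6-[(E)-2-[4-(benzyloxy)phenyl]ethenyl]-4-oxo-2,3-dihydro-4H-furo[3,2-c]pyran-3-yl]-2-oxoethyl}-2,2-dimethyl-4H-1,3-dioxin-4-one, via acid chloride 13 (not isolated), via lithium dienolate 14 (not isolated)
Conditions: 11, Me2C=C(Cl)NMe2, CH2Cl2, 0 °C; 12, LiN(SiMe3)2 (2.5 equiv), THF, −78 °C; acid chloride added at −78 °C; AcOH quench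
Reagents that add atoms: none
Why: Vinylogous Claisen acylation of the dioxinone dienolate at its gamma carbon by an acid chloride made under neutral conditions; the excess dienolate deprotonates the product between its two carbonyl groups, which shields C3–H, and any epimerisation at C3 through a ketene is self-correcting because C2 is untouched and trans is favoured.

Step 7
Reactants: 15 6-{2-[(2S,3S)-2-[3,4-bis(benzyloxy)phenyl]-6-[(E)-2-[4-(benzyloxy)phenyl]ethenyl]-4-oxo-2,3-dihydro-4H-furo[3,2-c]pyran-3-yl]-2-oxoethyl}-2,2-dimethyl-4H-1,3-dioxin-4-one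
Product: 17 (2S,3S)-2-[3,4-bis(benzyloxy)phenyl]-6-[(E)-2-[4-(benzyloxy)phenyl]ethenyl]-3-(4-hydroxy-2-oxo-2H-pyran-6-yl)-2,3-dihydro-4H-furo[3,2-c]pyran-4-one, via acylketene 16 (not isolated)
Conditions: PhMe, 110 °C, dilute, light excluded
Reagents that add atoms: none
Why: Thermal retro-hetero-Diels–Alder loss of acetone from the dioxinone gives acylketene 16, which is captured by the enol oxygen of the neighbouring ketone to close ring C as the 4-hydroxy-2-pyranone; the medium is neutral and no free hydroxyl competes for the ketene.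

Step 8
Reactants: 17 (2S,3S)-2-[3,4-bis(benzyloxy)phenyl]-6-[(E)-2-[4-(benzyloxy)phenyl]ethenyl]-3-(4-hydroxy-2-oxo-2H-pyran-6-yl)-2,3-dihydro-4H-furo[3,2-c]pyran-4-one
Product: 18 (2S,3S)-2-(3,4-dihydroxyphenyl)-3-(4-hydroxy-2-oxo-2H-pyran-6-yl)-6-[(E)-2-(4-hydroxyphenyl)ethenyl]-2,3-dihydro-4H-furo[3,2-c]pyran-4-one
Conditions: BCl3, C6HMe5, CH2Cl2, −78 °C; then H2O
Reagents that add atoms: none
Why: Lewis acid cleavage of aryl benzyl ethers by BCl3 with pentamethylbenzene as a non-basic benzyl cation scavenger; nothing is reduced, so the styryl alkene survives, the scavenger keeps benzyl cations off the electron-rich rings, and the absence of base avoids quinone methide opening of ring B.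

## Compound list

1 | dehydroacetic acid (3-acetyl-4-hydroxy-6-methyl-2H-pyran-2-one) | CC(=O)c1c(O)cc(C)oc1=O | starting material
2 | 3-[(2E)-3-(dimethylamino)prop-2-enoyl]-4-hydroxy-6-methyl-2H-pyran-2-one | CN(C)/C=C/C(=O)c1c(O)cc(C)oc1=O | intermediate
3 | 7-methyl-4H,5H-pyrano[4,3-b]pyran-4,5-dione | O=C1C=COC2=C1C(=O)OC(C)=C2 | intermediate
4 | [3,4-bis(benzyloxy)phenyl]boronic acid | OB(O)c1ccc(OCc2ccccc2)c(OCc2ccccc2)c1 | starting material
5 | (2S)-2-[3,4-bis(benzyloxy)phenyl]-7-methyl-2,3-dihydro-4H,5H-pyrano[4,3-b]pyran-4,5-dione | O=C1C[C@@H](c3ccc(OCc4ccccc4)c(OCc4ccccc4)c3)Oc2cc(C)oc(=O)c12 | intermediate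
6 | (2S)-2-[3,4-bis(benzyloxy)phenyl]-4-methoxy-7-methyl-2H,5H-pyrano[4,3-b]pyran-5-one | COC1=C[C@@H](c3ccc(OCc4ccccc4)c(OCc4ccccc4)c3)Oc2cc(C)oc(=O)c12 | intermediate
7 | (2R,3R)-3-[acetoxy(phenyl)-λ3-iodanyl]-2-[3,4-bis(benzyloxy)phenyl]-4,4-dimethoxy-7-methyl-3,4-dihydro-2H,5H-pyrano[4,3-b]pyran-5-one (iodanyl group trans to the aryl group; C2 is spatially as in 5, its descriptor changes by priority only) | COC1(OC)[C@H]([I](OC(C)=O)c5ccccc5)[C@@H](c3ccc(OCc4ccccc4)c(OCc4ccccc4)c3)Oc2cc(C)oc(=O)c12 | intermediate
8 | methyl (2S,3S)-2-[3,4-bis(benzyloxy)phenyl]-6-methyl-4-oxo-2,3-dihydro-4H-furo[3,2-c]pyran-3-carboxylate | COC(=O)[C@H]1c2c(cc(C)oc2=O)O[C@@H]1c1ccc(OCc2ccccc2)c(OCc2ccccc2)c1 | intermediate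
9 | (2S,3S)-2-[3,4-bis(benzyloxy)phenyl]-6-methyl-4-oxo-2,3-dihydro-4H-furo[3,2-c]pyran-3-carboxylic acid | OC(=O)[C@H]1c2c(cc(C)oc2=O)O[C@@H]1c1ccc(OCc2ccccc2)c(OCc2ccccc2)c1 | intermediate
10 | 4-(benzyloxy)benzaldehyde | O=Cc1ccc(OCc2ccccc2)cc1 | starting material
11 | (2S,3S)-2-[3,4-bis(benzyloxy)phenyl]-6-[(E)-2-[4-(benzyloxy)phenyl]ethenyl]-4-oxo-2,3-dihydro-4H-furo[3,2-c]pyran-3-carboxylic acid | OC(=O)[C@H]1c2c(cc(/C=C/c3ccc(OCc4ccccc4)cc3)oc2=O)O[C@@H]1c1ccc(OCc2ccccc2)c(OCc2ccccc2)c1 | intermediate
12 | 2,2,6-trimethyl-4H-1,3-dioxin-4-one | CC1=CC(=O)OC(C)(C)O1 | starting material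
13 | (2S,3S)-2-[3,4-bis(benzyloxy)phenyl]-6-[(E)-2-[4-(benzyloxy)phenyl]ethenyl]-4-oxo-2,3-dihydro-4H-furo[3,2-c]pyran-3-carbonyl chloride | ClC(=O)[C@H]1c2c(cc(/C=C/c3ccc(OCc4ccccc4)cc3)oc2=O)O[C@@H]1c1ccc(OCc2ccccc2)c(OCc2ccccc2)c1 | intermediate
14 | lithium 2,2-dimethyl-6-methylidene-6H-1,3-dioxin-4-olate | [Li+].C=C1C=C([O-])OC(C)(C)O1 | intermediate
15 | 6-{2-[(2S,3S)-2-[3,4-bis(benzyloxy)phenyl]-6-[(E)-2-[4-(benzyloxy)phenyl]ethenyl]-4-oxo-2,3-dihydro-4H-furo[3,2-c]pyran-3-yl]-2-oxoethyl}-2,2-dimethyl-4H-1,3-dioxin-4-one | CC1(C)OC(=O)C=C(CC(=O)[C@H]2c3c(cc(/C=C/c4ccc(OCc5ccccc5)cc4)oc3=O)O[C@@H]2c2ccc(OCc3ccccc3)c(OCc3ccccc3)c2)O1 | intermediate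
16 | 5-[(2S,3S)-2-[3,4-bis(benzyloxy)phenyl]-6-[(E)-2-[4-(benzyloxy)phenyl]ethenyl]-4-oxo-2,3-dihydro-4H-furo[3,2-c]pyran-3-yl]pent-1-ene-1,3,5-trione | O=C=CC(=O)CC(=O)[C@H]1c2c(cc(/C=C/c3ccc(OCc4ccccc4)cc3)oc2=O)O[C@@H]1c1ccc(OCc2ccccc2)c(OCc2ccccc2)c1 | intermediate
17 | (2S,3S)-2-[3,4-bis(benzyloxy)phenyl]-6-[(E)-2-[4-(benzyloxy)phenyl]ethenyl]-3-(4-hydroxy-2-oxo-2H-pyran-6-yl)-2,3-dihydro-4H-furo[3,2-c]pyran-4-one | O=c1cc(O)cc([C@H]2c3c(cc(/C=C/c4ccc(OCc5ccccc5)cc4)oc3=O)O[C@@H]2c2ccc(OCc3ccccc3)c(OCc3ccccc3)c2)o1 | intermediate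
18 | (2S,3S)-2-(3,4-dihydroxyphenyl)-3-(4-hydroxy-2-oxo-2H-pyran-6-yl)-6-[(E)-2-(4-hydroxyphenyl)ethenyl]-2,3-dihydro-4H-furo[3,2-c]pyran-4-one | O=c1cc(O)cc([C@H]2c3c(cc(/C=C/c4ccc(O)cc4)oc3=O)O[C@@H]2c2ccc(O)c(O)c2)o1 | target

## Step count and least certain steps

Total: 8 steps. Longest linear sequence: 8 steps (1 to 18); 4, 10 and 12 are commercial.

**Step 3 (key step, the one proposed new method).**
- The C2 aryl group may migrate instead of the ring-fusion carbon, since the dialkoxyphenyl ring is electron-rich.
- The benzylic C2–O1 bond may ionise in acid before or after the shift, with racemisation at C2 or ring opening by methanol.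
- Enol ether formation may be slow because the C4 ketone is a vinylogous ester carbonyl, which gives that ionisation more time.
- The iodane may attack C8 of the pyranone or the dialkoxyarene.
- Fallback (known chemistry, different bond construction): from 1, deacetylation in hot aqueous H2SO4 gives 4-hydroxy-6-methyl-2H-pyran-2-one F1. From 4, oxidative Heck coupling with methyl acrylate (Pd(OAc)2, O2) gives methyl (2E)-3-[3,4-bis(benzyloxy)phenyl]prop-2-enoate F2. Mn(OAc)3-mediated oxidative radical annulation of F1 with F2 in AcOH forms C3–C3a by radical addition and O1–C2 by capture of the oxidised benzylic radical, giving the racemic trans ester F3. Preparative chromatography on a chiral stationary phase then delivers 8, where the route resumes.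

**Step 2.**
- The product may open by retro-oxa-Michael reaction under the reaction conditions, eroding enantiomeric purity.
- The electron-rich boronic acid may protodeboronate.
- Facial selectivity on this new acceptor may be insufficient.
- Fallback: from 1, piperidine-catalysed aldol condensation with commercial 3,4-bis(benzyloxy)benzaldehyde gives 3-[(2E)-3-[3,4-bis(benzyloxy)phenyl]prop-2-enoyl]-4-hydroxy-6-methyl-2H-pyran-2-one F4. Amine- or acid-mediated oxa-Michael closure gives the racemic dione F5. Separation on a chiral stationary phase gives 5, and the unwanted enantiomer is re-equilibrated through F4 with Et3N and recycled.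

**Step 5.**
- Conversion may be incomplete because the magnesium carboxylate is poorly soluble.
- Methoxide may attack the ring A lactone on prolonged heating.
- The electron-rich aldehyde may be slow to dehydrate.
- Fallback: from 8, SeO2 in hot dioxane oxidises the ring A methyl group to methyl (2S,3S)-2-[3,4-bis(benzyloxy)phenyl]-6-formyl-4-oxo-2,3-dihydro-4H-furo[3,2-c]pyran-3-carboxylate F6. Horner–Wadsworth–Emmons olefination with the lithium salt of diethyl [4-(benzyloxy)benzyl]phosphonate at −78 °C gives the (E)-styryl methyl ester F7. Me3SnOH cleavage as in step 4 gives 11.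

**Step 6.**
- The basic dienolate may cause beta-elimination of O1 from a C3 enolate or ketene, opening ring B.
- The dienolate may add in conjugate fashion to the styrylpyranone.
- O-acylation or double acylation of the dienolate may occur.
- Fallback (no strong base): from 11, thioesterification with EtSH (carbodiimide, DMAP cat.) gives the S-ethyl thioester F8, and Fukuyama reduction (Et3SiH, Pd/C) gives the 3-carbaldehyde F9. Separately, 12 is converted with LiN(iPr)2 and Me3SiCl into the silyl dienol ether F10. BF3·OEt2-mediated vinylogous Mukaiyama aldol addition of F10 to F9 gives the hydroxy dioxinone F11, and Dess–Martin oxidation gives 15.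

## Further compounds

F1 | step 3 | 4-hydroxy-6-methyl-2H-pyran-2-one | Cc1cc(O)cc(=O)o1
F2 | step 3 | methyl (2E)-3-[3,4-bis(benzyloxy)phenyl]prop-2-enoate | COC(=O)/C=C/c1ccc(OCc2ccccc2)c(OCc2ccccc2)c1
F3 | step 3 | racemic methyl trans-2-[3,4-bis(benzyloxy)phenyl]-6-methyl-4-oxo-2,3-dihydro-4H-furo[3,2-c]pyran-3-carboxylate (1:1 mixture of 8 and its enantiomer) | COC(=O)[C@H]1c2c(cc(C)oc2=O)O[C@@H]1c1ccc(OCc2ccccc2)c(OCc2ccccc2)c1.COC(=O)[C@@H]1c2c(cc(C)oc2=O)O[C@H]1c1ccc(OCc2ccccc2)c(OCc2ccccc2)c1
F4 | step 2 | 3-[(2E)-3-[3,4-bis(benzyloxy)phenyl]prop-2-enoyl]-4-hydroxy-6-methyl-2H-pyran-2-one | O=C(/C=C/c1ccc(OCc2ccccc2)c(OCc2ccccc2)c1)c1c(O)cc(C)oc1=O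
F5 | step 2 | racemic 2-[3,4-bis(benzyloxy)phenyl]-7-methyl-2,3-dihydro-4H,5H-pyrano[4,3-b]pyran-4,5-dione (1:1 mixture of 5 and its enantiomer) | O=C1C[C@@H](c3ccc(OCc4ccccc4)c(OCc4ccccc4)c3)Oc2cc(C)oc(=O)c12.O=C1C[C@H](c3ccc(OCc4ccccc4)c(OCc4ccccc4)c3)Oc2cc(C)oc(=O)c12
F6 | step 5 | methyl (2S,3S)-2-[3,4-bis(benzyloxy)phenyl]-6-formyl-4-oxo-2,3-dihydro-4H-furo[3,2-c]pyran-3-carboxylate | COC(=O)[C@H]1c2c(cc(C=O)oc2=O)O[C@@H]1c1ccc(OCc2ccccc2)c(OCc2ccccc2)c1
F7 | step 5 | methyl (2S,3S)-2-[3,4-bis(benzyloxy)phenyl]-6-[(E)-2-[4-(benzyloxy)phenyl]ethenyl]-4-oxo-2,3-dihydro-4H-furo[3,2-c]pyran-3-carboxylate | COC(=O)[C@H]1c2c(cc(/C=C/c3ccc(OCc4ccccc4)cc3)oc2=O)O[C@@H]1c1ccc(OCc2ccccc2)c(OCc2ccccc2)c1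
F8 | step 6 | S-ethyl (2S,3S)-2-[3,4-bis(benzyloxy)phenyl]-6-[(E)-2-[4-(benzyloxy)phenyl]ethenyl]-4-oxo-2,3-dihydro-4H-furo[3,2-c]pyran-3-carbothioate | CCSC(=O)[C@H]1c2c(cc(/C=C/c3ccc(OCc4ccccc4)cc3)oc2=O)O[C@@H]1c1ccc(OCc2ccccc2)c(OCc2ccccc2)c1
F9 | step 6 | (2S,3S)-2-[3,4-bis(benzyloxy)phenyl]-6-[(E)-2-[4-(benzyloxy)phenyl]ethenyl]-4-oxo-2,3-dihydro-4H-furo[3,2-c]pyran-3-carbaldehyde | O=C[C@H]1c2c(cc(/C=C/c3ccc(OCc4ccccc4)cc3)oc2=O)O[C@@H]1c1ccc(OCc2ccccc2)c(OCc2ccccc2)c1
F10 | step 6 | [(2,2-dimethyl-6-methylidene-6H-1,3-dioxin-4-yl)oxy]trimethylsilane | C=C1C=C(O[Si](C)(C)C)OC(C)(C)O1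
F11 | step 6 | 6-{2-hydroxy-2-[trans-2-[3,4-bis(benzyloxy)phenyl]-6-[(E)-2-[4-(benzyloxy)phenyl]ethenyl]-4-oxo-2,3-dihydro-4H-furo[3,2-c]pyran-3-yl]ethyl}-2,2-dimethyl-4H-1,3-dioxin-4-one (ring centres spatially as in 11, both carbinol epimers) | CC1(C)OC(=O)C=C(CC(O)[C@H]2c3c(cc(/C=C/c4ccc(OCc5ccccc5)cc4)oc3=O)O[C@@H]2c2ccc(OCc3ccccc3)c(OCc3ccccc3)c2)O1
A1 | alternative 1 | (2S,3S)-2-[3,4-bis(benzyloxy)phenyl]-3-[4-(benzyloxy)-2-oxo-2H-pyran-6-yl]-6-[(E)-2-[4-(benzyloxy)phenyl]ethenyl]-2,3-dihydro-4H-furo[3,2-c]pyran-4-one | O=c1cc(OCc2ccccc2)cc([C@H]2c3c(cc(/C=C/c4ccc(OCc5ccccc5)cc4)oc3=O)O[C@@H]2c2ccc(OCc3ccccc3)c(OCc3ccccc3)c2)o1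
A2 | alternative 1 | 3-{[4-(benzyloxy)-2-oxo-2H-pyran-6-yl]methylidene}-6-[(E)-2-[4-(benzyloxy)phenyl]ethenyl]-2H-pyran-2,4(3H)-dione | O=C1OC(/C=C/c2ccc(OCc3ccccc3)cc2)=CC(=O)C1=Cc1cc(OCc2ccccc2)cc(=O)o1
A3 | alternative 1 | trans-2,5-dimethylthiolan-1-ium [3,4-bis(benzyloxy)phenyl]methylide (representative chiral ylide, drawn without its configuration) | CC1CCC(C)[S+]1[CH-]c1ccc(OCc2ccccc2)c(OCc2ccccc2)c1
A4 | alternative 2 | trans-(2S,3R)-2-[3,4-bis(benzyloxy)phenyl]-6-[(E)-2-[4-(benzyloxy)phenyl]ethenyl]-3-{[(tert-butyldiphenylsilyl)oxy]methyl}-2,3-dihydro-4H-furo[3,2-c]pyran-4-one | CC(C)(C)[Si](c1ccccc1)(c1ccccc1)OC[C@H]1c2c(cc(/C=C/c3ccc(OCc4ccccc4)cc3)oc2=O)O[C@@H]1c1ccc(OCc2ccccc2)c(OCc2ccccc2)c1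
A5 | alternative 2 | 4,5-trans-3-[(4E)-5-[4-(benzyloxy)phenyl]-3-oxopent-4-enoyl]-5-[3,4-bis(benzyloxy)phenyl]-4-{[(tert-butyldiphenylsilyl)oxy]methyl}oxolan-2-one | CC(C)(C)[Si](c1ccccc1)(c1ccccc1)OC[C@H]1C(C(=O)CC(=O)/C=C/c2ccc(OCc3ccccc3)cc2)C(=O)O[C@@H]1c1ccc(OCc2ccccc2)c(OCc2ccccc2)c1
A6 | alternative 3 | (2S,3S)-2-[3-(benzyloxy)-4-hydroxyphenyl]-3-[4-(benzyloxy)-2-oxo-2H-pyran-6-yl]-6-[(E)-2-[4-(benzyloxy)phenyl]ethenyl]-2,3-dihydro-4H-furo[3,2-c]pyran-4-one | O=c1cc(OCc2ccccc2)cc([C@H]2c3c(cc(/C=C/c4ccc(OCc5ccccc5)cc4)oc3=O)O[C@@H]2c2ccc(O)c(OCc3ccccc3)c2)o1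
A7 | alternative 3 | 3-[(1R)-2-[3-(benzyloxy)-4-hydroxyphenyl]-1-[4-(benzyloxy)-2-oxo-2H-pyran-6-yl]ethyl]-6-[(E)-2-[4-(benzyloxy)phenyl]ethenyl]-4-hydroxy-2H-pyran-2-one | O=c1cc(OCc2ccccc2)cc([C@H](Cc2ccc(O)c(OCc3ccccc3)c2)c2c(O)cc(/C=C/c3ccc(OCc4ccccc4)cc3)oc2=O)o1
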